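**Plan**

- Numbering: ring A is C1 (bridge CH2), C2 (OMe), C3 (Me), C4 (OH), C5 (Ac), C6 (OH); ring B is C1' (bridge), C2' (OH), C3' (Ac), C4' (OH), C5' (prenyl), C6' (OMe). Enabling feature: ring B carries oxygen on C2', C4', C6' and carbon on C1', C3', C5', with methoxy carbon C6' between bridge carbon C1' and prenyl carbon C5'. This is the pattern formed when a 2-alkyl-3-siloxy vinylketene (C1' to C4') takes up an alkoxyalkyne (C5', C6').
- Retrosynthetic cuts, in order: the two aryl–acetyl bonds (C5 and C3'); ring B at C4'–C5' and C6'–C1'; the cyclobutenone into a siloxyalkyne and ketene; the alkyne carbon from an arylacetic ester; the side chain back to formylated methylphloroglucinol.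
- Forward order: ring A is bought and functionalised, the four-membered ring is built on the bridge carbon (step 8), ring B arises in step 10, then silyl-to-MOM exchange, twofold lithiation/acetylation and global MOM removal.
- Stereochemistry: the target has no stereocentre and no stereogenic alkene. Control is regiochemical only: steric differentiation of the ring A hydroxyls and ynol ether polarity in the [2+2] step.

Key step: step 10

Remarks: Ar = 2-methoxy-4,6-bis(methoxymethoxy)-3-methylphenyl; MOM = methoxymethyl. Assumption: ketene is generated from acetone in a hot-wire generator and passed directly into the reaction, so acetone counts as a starting material and ketene as an intermediate that is not isolated.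

**Route**

Step 1
Reactants: 1 2,4,6-trihydroxytoluene
Product: 3 2,4,6-trihydroxy-3-methylbenzaldehyde, via iminium chloride 2 (not isolated)
Conditions: POCl3, DMF, EtOAc, 0 °C → rt; then H2O, 50 °C
Reagents that add atoms: N,N-dimethylformamide, CN(C)C=O (formyl carbon); water, O (formyl oxygen)
Why: Vilsmeier–Haack formylation of the strongly activated phloroglucinol nucleus, whose two free ring positions are equivalent, so a single aldehyde should form.

Step 2
Reactants: 3 2,4,6-trihydroxy-3-methylbenzaldehyde
Product: 4 2-hydroxy-4,6-bis(methoxymethoxy)-3-methylbenzaldehyde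
Conditions: MOMCl (2.1 equiv), i-Pr2NEt, CH2Cl2–THF, 0 °C → rt
Reagents that add atoms: chloromethyl methyl ether, COCCl
Why: Phenol O-alkylation under mild amine base should take the unchelated para hydroxyl first and then the less hindered ortho hydroxyl at C6, because the C2 hydroxyl is wedged between formyl and methyl and held in a hydrogen bond to the carbonyl; any regioisomer would be removed by chromatography.

Step 3
Reactants: 4 2-hydroxy-4,6-bis(methoxymethoxy)-3-methylbenzaldehyde
Product: 5 2-methoxy-4,6-bis(methoxymethoxy)-3-methylbenzaldehyde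
Conditions: MeI, K2CO3, DMF, 40 °C
Reagents that add atoms: iodomethane, CI
Why: Williamson methylation of the one remaining, chelated phenol, which carbonate in warm DMF is known to alkylate in ortho-hydroxybenzaldehydes.

Step 4
Reactants: 5 2-methoxy-4,6-bis(methoxymethoxy)-3-methylbenzaldehyde
Product: 7 2-[2-methoxy-4,6-bis(methoxymethoxy)-3-methylphenyl]acetonitrile, via tosylvinyl formamide potassium salt 6 (not isolated)
Conditions: TosMIC, t-BuOK, DME, −40 °C; then MeOH, reflux
Reagents that add atoms: p-toluenesulfonylmethyl isocyanide, Cc1ccc(cc1)S(=O)(=O)C[N+]#[C-]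
Why: Van Leusen reductive cyanation, in which the TosMIC anion adds to the aldehyde, the oxazoline opens under excess strong base at low temperature, and methanolysis removes formyl and sulfinate to leave the one-carbon-homologated nitrile under purely basic conditions that spare the MOM ethers.

Step 5
Reactants: 7 2-[2-methoxy-4,6-bis(methoxymethoxy)-3-methylphenyl]acetonitrile
Product: 9 2-[2-methoxy-4,6-bis(methoxymethoxy)-3-methylphenyl]acetic acid, via potassium arylacetate 8 (not isolated)
Conditions: KOH, EtOH–H2O, reflux; then 1 M HCl to pH 4, 0 °C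
Reagents that add atoms: potassium hydroxide, [K+].[OH-]; water, O
Why: Alkaline hydrolysis of an unhindered arylacetonitrile, with MOM ethers stable to base and to a brief cold acidification to pH 4.

Step 6
Reactants: 9 2-[2-methoxy-4,6-bis(methoxymethoxy)-3-methylphenyl]acetic acid
Product: 10 methyl 2-[2-methoxy-4,6-bis(methoxymethoxy)-3-methylphenyl]acetate
Conditions: MeI, K2CO3, DMF, rt
Reagents that add atoms: iodomethane, CI
Why: Carboxylate O-alkylation gives the methyl ester without any acid.

Step 7
Reactants: 10 methyl 2-[2-methoxy-4,6-bis(methoxymethoxy)-3-methylphenyl]acetate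
Product: 13 triisopropyl({3-[2-methoxy-4,6-bis(methoxymethoxy)-3-methylphenyl]prop-1-yn-1-yl}oxy)silane, via dibromoketone lithium enolate 11 (not isolated), via lithium ynolate 12 (not isolated)
Conditions: CH2Br2, lithium 2,2,6,6-tetramethylpiperidide, THF, −78 °C, then 10; LiN(SiMe3)2, then sec-BuLi, −78 °C → rt; i-Pr3SiCl, −78 → 0 °C
Reagents that add atoms: dibromomethane, BrCBr; chlorotriisopropylsilane, CC(C)[Si](Cl)(C(C)C)C(C)C
Why: Kowalski ynolate formation, in which LiCHBr2 acylation gives the dibromoketone enolate, bromine–lithium exchange triggers the carbenoid 1,2-shift of the ArCH2 group to the ynolate, and the bulky silyl chloride silylates on oxygen; the di-ortho-substituted electron-rich aryl conjugates poorly with an ester enolate, so competing α-deprotonation should be limited.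

Step 8
Reactants: 13 triisopropyl({3-[2-methoxy-4,6-bis(methoxymethoxy)-3-methylphenyl]prop-1-yn-1-yl}oxy)silane; 14 acetone
Product: 16 2-[2-methoxy-4,6-bis(methoxymethoxy)-3-methylbenzyl]-3-(triisopropylsilyloxy)cyclobut-2-en-1-one, via ketene 15 (not isolated)
Conditions: acetone pyrolysed in a hot-wire ketene generator (about 700 °C), gas stream passed into 13 in CH2Cl2, 0 °C → rt
Reagents that add atoms: none
Why: Ketene–siloxyalkyne [2+2] cycloaddition, in which the nucleophilic benzyl-bearing alkyne carbon attacks the ketene carbonyl carbon, so the siloxy group ends at C3 and the benzyl group at C2 of the cyclobutenone.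

Step 9
Reactants: 17 chloroacetaldehyde dimethyl acetal; 18 prenyl bromide
Product: 20 1-methoxy-5-methylhex-4-en-1-yne, via sodium methoxyacetylide 19 (not isolated)
Conditions: NaNH2 (3.0 equiv), liquid NH3, −33 °C; then 18, −78 → −33 °C
Reagents that add atoms: none
Why: Twofold elimination (methanol, then HCl) and deprotonation give the alkoxyacetylide, which should be alkylated by the primary allylic bromide at its unhindered carbon (SN2); exactly three equivalents of amide leave no base to isomerise the skipped enyne.

Step 10
Reactants: 16 2-[2-methoxy-4,6-bis(methoxymethoxy)-3-methylbenzyl]-3-(triisopropylsilyloxy)cyclobut-2-en-1-one; 20 1-methoxy-5-methylhex-4-en-1-yne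
Product: 25 3-methoxy-4-[2-methoxy-4,6-bis(methoxymethoxy)-3-methylbenzyl]-2-(3-methylbut-2-enyl)-5-(triisopropylsilyloxy)phenol, via siloxy vinylketene 21 (not isolated), via vinylcyclobutenone 22 (not isolated), via dienylketene 23 (not isolated), via cyclohexadienone 24 (not isolated)
Conditions: 20 (1.5 equiv), toluene, 110 °C, sealed tube
Reagents that add atoms: none
Why: Danheiser benzannulation: heat opens cyclobutenone 16 by four-electron electrocyclic cleavage of its C1–C4 bond to siloxy vinylketene 21, whose ketene C=C adds to ynol ether 20 in a [2+2] cycloaddition to give 4-vinylcyclobutenone 22. A second four-electron opening gives dienylketene 23, and ring B closes as a six-membered carbocycle by thermal disrotatory six-electron electrocyclisation of the ketene carbon onto the terminal methylene, after which cyclohexadienone 24 tautomerises to phenol 25. The closest known reaction type is the thermal benzannulation of cyclobutenones with alkoxy- or siloxyalkynes to resorcinol monoethers. No stereocentre is formed. The selectivity needed is the regiochemistry of the [2+2] step, secured by ynol ether polarisation: the nucleophilic prenyl-bearing carbon β to oxygen attacks the electrophilic ketene carbonyl carbon, so C4'–C5' and C6'–C1' are formed and the methoxy carbon lies between the prenyl and bridge carbons. The ketene should prefer the electron-rich alkyne over the prenyl alkene, both ortho positions of ring A are blocked against acylation, and a methyl ynol ether cannot fragment by retro-ene reaction at this temperature.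

Step 11
Reactants: 25 3-methoxy-4-[2-methoxy-4,6-bis(methoxymethoxy)-3-methylbenzyl]-2-(3-methylbut-2-enyl)-5-(triisopropylsilyloxy)phenol
Product: 26 5-methoxy-4-[2-methoxy-4,6-bis(methoxymethoxy)-3-methylbenzyl]-6-(3-methylbut-2-enyl)benzene-1,3-diol
Conditions: n-Bu4NF, AcOH, THF, 0 °C
Reagents that add atoms: none
Why: Fluoride cleavage of the aryl silyl ether, buffered with acetic acid so that the electron-rich resorcinol is released as the neutral phenol.

Step 12
Reactants: 26 5-methoxy-4-[2-methoxy-4,6-bis(methoxymethoxy)-3-methylbenzyl]-6-(3-methylbut-2-enyl)benzene-1,3-diol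
Product: 27 3-methoxy-2-[2-methoxy-4,6-bis(methoxymethoxy)-3-methylbenzyl]-1,5-bis(methoxymethoxy)-4-(3-methylbut-2-enyl)benzene
Conditions: MOMCl, i-Pr2NEt, CH2Cl2, 0 °C → rt
Reagents that add atoms: chloromethyl methyl ether, COCCl
Why: Standard MOM protection of two unchelated phenols, which places the single remaining hydrogen of ring B between two MOM ethers, as it already is in ring A.

Step 13
Reactants: 27 3-methoxy-2-[2-methoxy-4,6-bis(methoxymethoxy)-3-methylbenzyl]-1,5-bis(methoxymethoxy)-4-(3-methylbut-2-enyl)benzene
Product: 30 mallotojaponin B tetrakis(methoxymethyl) ether, via dilithio species 28 (not isolated), via dilithium bis-adduct 29 (not isolated)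
Conditions: n-BuLi (2.4 equiv), THF, 0 °C; then MeC(O)N(OMe)Me, −78 → 0 °C; sat. aq. NH4Cl
Reagents that add atoms: N-methoxy-N-methylacetamide, CC(=O)N(C)OC
Why: Twofold directed ortho-metalation at the one ring hydrogen of each ring, each flanked by two cooperating MOM ethers, should outrun deprotonation at the crowded, non-coplanar benzylic positions, and the Weinreb amide stops each addition at the ketone (Weinreb ketone synthesis).

Step 14
Reactants: 30 mallotojaponin B tetrakis(methoxymethyl) ether
Product: 31 mallotojaponin B
Conditions: 3 M HCl, MeOH, 40 °C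
Reagents that add atoms: none
Why: Acid-catalysed acetal exchange with methanol removes all four MOM groups under mild conditions of the kind C-prenyl phenols tolerate, and the freed hydroxyls flanking each acetyl are tied up in hydrogen bonds, which should disfavour chroman formation.

**Compound list**

1 | 2,4,6-trihydroxytoluene | Cc1c(O)cc(O)cc1O | starting material
2 | N-(2,4,6-trihydroxy-3-methylbenzylidene)-N-methylmethanaminium chloride | C[N+](C)=Cc1c(O)c(C)c(O)cc1O.[Cl-] | intermediate
3 | 2,4,6-trihydroxy-3-methylbenzaldehyde | O=Cc1c(O)c(C)c(O)cc1O | intermediate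
4 | 2-hydroxy-4,6-bis(methoxymethoxy)-3-methylbenzaldehyde | O=Cc1c(O)c(C)c(OCOC)cc1OCOC | intermediate
5 | 2-methoxy-4,6-bis(methoxymethoxy)-3-methylbenzaldehyde | O=Cc1c(OC)c(C)c(OCOC)cc1OCOC | intermediate
6 | potassium salt of N-{2-[2-methoxy-4,6-bis(methoxymethoxy)-3-methylphenyl]-1-tosylethenyl}formamide (alkene geometry not defined) | [K+].O=C[N-]C(=Cc1c(OC)c(C)c(OCOC)cc1OCOC)S(=O)(=O)c1ccc(C)cc1 | intermediate
7 | 2-[2-methoxy-4,6-bis(methoxymethoxy)-3-methylphenyl]acetonitrile | N#CCc1c(OC)c(C)c(OCOC)cc1OCOC | intermediate
8 | potassium 2-[2-methoxy-4,6-bis(methoxymethoxy)-3-methylphenyl]acetate | [K+].[O-]C(=O)Cc1c(OC)c(C)c(OCOC)cc1OCOC | intermediate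
9 | 2-[2-methoxy-4,6-bis(methoxymethoxy)-3-methylphenyl]acetic acid | OC(=O)Cc1c(OC)c(C)c(OCOC)cc1OCOC | intermediate
10 | methyl 2-[2-methoxy-4,6-bis(methoxymethoxy)-3-methylphenyl]acetate | COC(=O)Cc1c(OC)c(C)c(OCOC)cc1OCOC | intermediate
11 | lithium 1,1-dibromo-3-[2-methoxy-4,6-bis(methoxymethoxy)-3-methylphenyl]prop-1-en-2-olate | [Li+].[O-]C(Cc1c(OC)c(C)c(OCOC)cc1OCOC)=C(Br)Br | intermediate
12 | lithium 3-[2-methoxy-4,6-bis(methoxymethoxy)-3-methylphenyl]prop-1-yn-1-olate | [Li+].[O-]C#CCc1c(OC)c(C)c(OCOC)cc1OCOC | intermediate
13 | triisopropyl({3-[2-methoxy-4,6-bis(methoxymethoxy)-3-methylphenyl]prop-1-yn-1-yl}oxy)silane | CC(C)[Si](OC#CCc1c(OC)c(C)c(OCOC)cc1OCOC)(C(C)C)C(C)C | intermediate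
14 | acetone | CC(C)=O | starting material
15 | ketene | C=C=O | intermediate
16 | 2-[2-methoxy-4,6-bis(methoxymethoxy)-3-methylbenzyl]-3-(triisopropylsilyloxy)cyclobut-2-en-1-one | O=C1CC(O[Si](C(C)C)(C(C)C)C(C)C)=C1Cc1c(OC)c(C)c(OCOC)cc1OCOC | intermediate
17 | chloroacetaldehyde dimethyl acetal (2-chloro-1,1-dimethoxyethane) | COC(CCl)OC | starting material
18 | prenyl bromide (1-bromo-3-methylbut-2-ene) | CC(C)=CCBr | starting material
19 | sodium methoxyacetylide | [Na+].[C-]#COC | intermediate
20 | 1-methoxy-5-methylhex-4-en-1-yne | COC#CCC=C(C)C | intermediate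
21 | 2-[2-methoxy-4,6-bis(methoxymethoxy)-3-methylbenzyl]-3-(triisopropylsilyloxy)buta-1,3-dien-1-one | O=C=C(Cc1c(OC)c(C)c(OCOC)cc1OCOC)C(=C)O[Si](C(C)C)(C(C)C)C(C)C | intermediate
22 | racemic 3-methoxy-4-[2-methoxy-4,6-bis(methoxymethoxy)-3-methylbenzyl]-2-(3-methylbut-2-enyl)-4-[1-(triisopropylsilyloxy)ethenyl]cyclobut-2-en-1-one | O=C1C(CC=C(C)C)=C(OC)C1(Cc1c(OC)c(C)c(OCOC)cc1OCOC)C(=C)O[Si](C(C)C)(C(C)C)C(C)C | intermediate
23 | 3-methoxy-4-[2-methoxy-4,6-bis(methoxymethoxy)-3-methylbenzyl]-2-(3-methylbut-2-enyl)-5-(triisopropylsilyloxy)hexa-1,3,5-trien-1-one, ketenyl and siloxyvinyl groups cis on the central double bond | O=C=C(CC=C(C)C)/C(OC)=C(/Cc1c(OC)c(C)c(OCOC)cc1OCOC)C(=C)O[Si](C(C)C)(C(C)C)C(C)C | intermediate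
24 | 3-methoxy-4-[2-methoxy-4,6-bis(methoxymethoxy)-3-methylbenzyl]-2-(3-methylbut-2-enyl)-5-(triisopropylsilyloxy)cyclohexa-2,4-dien-1-one | O=C1CC(O[Si](C(C)C)(C(C)C)C(C)C)=C(Cc2c(OC)c(C)c(OCOC)cc2OCOC)C(OC)=C1CC=C(C)C | intermediate
25 | 3-methoxy-4-[2-methoxy-4,6-bis(methoxymethoxy)-3-methylbenzyl]-2-(3-methylbut-2-enyl)-5-(triisopropylsilyloxy)phenol | COc1c(CC=C(C)C)c(O)cc(O[Si](C(C)C)(C(C)C)C(C)C)c1Cc1c(OC)c(C)c(OCOC)cc1OCOC | intermediate
26 | 5-methoxy-4-[2-methoxy-4,6-bis(methoxymethoxy)-3-methylbenzyl]-6-(3-methylbut-2-enyl)benzene-1,3-diol | COc1c(CC=C(C)C)c(O)cc(O)c1Cc1c(OC)c(C)c(OCOC)cc1OCOC | intermediate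
27 | 3-methoxy-2-[2-methoxy-4,6-bis(methoxymethoxy)-3-methylbenzyl]-1,5-bis(methoxymethoxy)-4-(3-methylbut-2-enyl)benzene | COc1c(CC=C(C)C)c(OCOC)cc(OCOC)c1Cc1c(OC)c(C)c(OCOC)cc1OCOC | intermediate
28 | dilithio derivative of 27, lithiated at the one free ring position of ring A and of ring B | COc1c(CC=C(C)C)c(OCOC)c([Li])c(OCOC)c1Cc1c(OC)c(C)c(OCOC)c([Li])c1OCOC | intermediate
29 | dilithium bis(alkoxide) from twofold addition of 28 to N-methoxy-N-methylacetamide (diastereomer mixture) | COc1c(CC=C(C)C)c(OCOC)c(C(C)([O-])N(C)OC)c(OCOC)c1Cc1c(OC)c(C)c(OCOC)c(C(C)([O-])N(C)OC)c1OCOC.[Li+].[Li+] | intermediate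
30 | mallotojaponin B tetrakis(methoxymethyl) ether, 1-{3-[3-acetyl-6-methoxy-2,4-bis(methoxymethoxy)-5-(3-methylbut-2-enyl)benzyl]-4-methoxy-2,6-bis(methoxymethoxy)-5-methylphenyl}ethan-1-one | COc1c(CC=C(C)C)c(OCOC)c(C(C)=O)c(OCOC)c1Cc1c(OC)c(C)c(OCOC)c(C(C)=O)c1OCOC | intermediate
31 | mallotojaponin B, 1-{3-[3-acetyl-2,4-dihydroxy-6-methoxy-5-(3-methylbut-2-enyl)benzyl]-2,6-dihydroxy-4-methoxy-5-methylphenyl}ethan-1-one | COc1c(C)c(O)c(C(C)=O)c(O)c1Cc1c(O)c(C(C)=O)c(O)c(CC=C(C)C)c1OC | target

**Count**

Total steps: 14. Longest linear sequence: 13 steps (steps 1 to 8 and 10 to 14); step 9 is a one-step side branch.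

**Steps most likely to fail**

Step 10. The cyclobutenone is a vinylogous silyl ester, so its electrocyclic opening may be slow at 110 °C. During prolonged heating it may lose the silyl group to adventitious moisture, and the product phenol may be O-acylated by the vinylketene. The fallback separates generation of the vinylketene from the aromatisation. Setting out from 16 and 20, irradiation through Pyrex at room temperature in benzene should open the cyclobutenone photochemically to 21, which is trapped by 20 to give vinylcyclobutenone 22. This is isolated and then heated briefly on its own in toluene, passing through 23 and 24 to rejoin the route at 25. This fallback makes no compound outside the list (entry F0).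

Step 7. The bases may deprotonate the ester α to the carbonyl instead of adding LiCHBr2. The sec-butyllithium may metalate the ring position between the two MOM ethers, and silylation of the ynolate may occur partly on carbon. The fallback reaches the same ynolate by oxidation of an acetylide. Setting out from ester 10, reduction with i-Bu2AlH at −78 °C would give 2-[2-methoxy-4,6-bis(methoxymethoxy)-3-methylphenyl]acetaldehyde F1. Seyferth–Gilbert homologation with dimethyl (1-diazo-2-oxopropyl)phosphonate and K2CO3 in methanol would give 3-[2-methoxy-4,6-bis(methoxymethoxy)-3-methylphenyl]prop-1-yne F2. Deprotonation with n-BuLi and oxidation of the lithium acetylide with t-BuOOLi (Julia ynolate synthesis) would give ynolate 12, and silylation with i-Pr3SiCl rejoins the route at 13.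

Step 13. Lithiation may stray to the diarylmethane or prenyl CH2 groups. The second ring may fail to metalate fully, leaving monoacetyl material, and the hindered aryllithium may enolise the Weinreb amide instead of adding to it. The fallback replaces carbanion chemistry by electrophilic substitution. Setting out from resorcinol 26, 3 M HCl in methanol at room temperature would remove the two ring A MOM groups to give 4-(4,6-dihydroxy-2-methoxy-3-methylbenzyl)-5-methoxy-6-(3-methylbut-2-enyl)benzene-1,3-diol F3. Twofold Friedel–Crafts C-acetylation with Ac2O and BF3·OEt2 at the single free position of each ring, kept cold and short to spare the prenyl group, followed by K2CO3 in methanol to cleave any aryl acetates, should lead directly to 31.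

**Further compounds**

F0 | step 10 | none | none
F1 | step 7 | 2-[2-methoxy-4,6-bis(methoxymethoxy)-3-methylphenyl]acetaldehyde | O=CCc1c(OC)c(C)c(OCOC)cc1OCOC
F2 | step 7 | 3-[2-methoxy-4,6-bis(methoxymethoxy)-3-methylphenyl]prop-1-yne | C#CCc1c(OC)c(C)c(OCOC)cc1OCOC
F3 | step 13 | 4-(4,6-dihydroxy-2-methoxy-3-methylbenzyl)-5-methoxy-6-(3-methylbut-2-enyl)benzene-1,3-diol | COc1c(CC=C(C)C)c(O)cc(O)c1Cc1c(OC)c(C)c(O)cc1O
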